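## Structural features

The target 22 is a depside in which two hexasubstituted benzene rings are held together by a single aryl ester, running from the carboxyl carbon on ring A to the oxygen on C4 of ring B. Ring A carries, in order, the ester carbonyl on C1, methyls on C2 and C3, a hydroxyl on C4, a formyl group on C5 and a hydroxyl on C6; ring B carries CO2Me on C1, methyls on C2 and C3, the acyloxy oxygen on C4, a methyl on C5 and a methoxy group on C6. The molecule has no stereocentre and no stereogenic double bond, so every selectivity question is one of regiochemistry around the two rings. The fragile groups are the phenyl ester (cleaved by bases and nucleophiles), the aldehyde between two phenols, the ring A hydroxy acid once it is free (it loses CO2 in hot or strongly acidic media) and the ring B methyl ether, which lies ortho to an ester and is therefore open to attack by boron halides. The real difficulty is twofold: the contiguous substituent order of ring A cannot be reached by electrophilic substitution of a simple arene, and the ester has to be made from an acid with two ortho substituents and a phenol with two ortho methyls while free phenols and an aldehyde are present. The key step uses the fact that on ring A the oxygens on C6 and C4 are meta with only C5 between them, the carboxyl on C1 is next to C6, and C2 and C3 bear methyls. A methyl(vinyl)ketene and an ynol ether deliver exactly this arrangement when C6 (ketene carbonyl carbon), C5 and C4 (alkyne carbons) and C3, C2 and C1 (ketene α-carbon and vinyl carbons) are joined into a phenol, so that only the formyl carbon on C5 has to be added afterwards.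

## Logic of the disconnections

22 ⇒ 15 + 21. The C(=O)–O bond of the aryl ester is cut. It is the only link between the rings and the most base-labile bond, so it is formed last. The cut gives two arenes of similar size that are made in parallel. The forward step must acylate a phenol flanked by two methyls with an acid flanked by methyl and hydroxyl, without protecting the ring A phenols and without touching the aldehyde.

15 ⇒ 14. The O–ethyl bond at C4 and the O–benzyl bond of the ester are cut. Both are removed together and only after formylation. The reverse order (ether cleavage first, formylation of the free acid second) is rejected, because it would expose a decarboxylation-prone hydroxy acid to a strong Lewis acid. With the formyl group in place, the boron reagent has a chelation site next to the ethyl ether. The gain is that 14 has no free carboxyl and only one free phenol. The forward step needs a boron halide strong enough for an ethyl aryl ether and cold enough to spare CHO and CO2H.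

14 ⇒ 13. The C5–CHO bond is cut. C5 is the only unsubstituted ring carbon of 13 and lies between the two oxygens. Removing this one carbon, which the annulation cannot bring, leaves exactly the product of the key step. The forward step must formylate a crowded position ortho to a free phenol; regiochemistry is not in question.

13 ⇒ 7 + 8 (key disconnection). Three ring A bonds are cut: C6–C5, C4–C3 and C6–C1. Cutting here turns a pentasubstituted arene into an open-chain diazo ketone and a two-carbon alkyne, and every ring A substituent except the formyl carbon is fixed by the connectivity of the partners. The skeletons of 7 and 13 agree atom for atom with this mechanism. The benzyl ester is kept because one reagent later removes it together with the ethyl ether. The forward step needs clean Wolff migration of the alkenyl group, head-to-tail (2+2) addition of the ynol ether, and an electrocyclic cascade that ends on the ester-bearing alkene carbon.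

7 ⇒ 5. The C=N2 bond at C5 of the hexenoate chain is cut back to a methylene. The shorter-looking path, acylation of a diazoalkane by 4, is not used. Diazoalkanes add as 1,3-dipoles to fumarate-type alkenes such as those of 4 and 7, and the reagent needed would be a volatile, explosive diazoalkane in excess. The gain is that 5 is a stable ketone and the diazo group is introduced last under mild conditions. The forward step needs enolisation at the only enolisable carbon next to the ketone and diazo transfer without Michael self-condensation.

5 ⇒ 3 (through 4). The bond between the ketone carbon C4 and the ethyl CH2 is cut. This traces the ketone to a carboxyl that is already in place with the right alkene geometry. The forward step must transfer an ethyl group to an acid chloride without adding to the enoate or the benzyl ester, which calls for an organozinc reagent under palladium catalysis.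

3 ⇒ 1 + 2. The ester C–O bond at C4 of the butenedioate is cut. Both carbon frameworks are then commercial. The forward step needs site selection between two carboxyls, which rests on the greater hindrance of the one on the methyl-bearing carbon. The E geometry must be kept, since it stops 4 from closing to a cyclic anhydride.

21 ⇒ 19 (through 20). The ring B C4–O bond is cut and replaced by C–Br. This oxygen sits between two methyls and meta to the other oxygen, so no electrophilic oxygenation can place it directly, whereas a halogen can be put on the last free carbon. The forward step needs a cross-coupling that tolerates two ortho methyls and an oxidation that spares the ester.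

19 ⇒ 18. The C4–Br bond is cut. C4 is the only unsubstituted ring carbon of 18, so no regiochemical choice arises. The forward step must be ionic bromination of a ring that carries a deactivating ester, without benzylic bromination.

18 ⇒ 17. The two O–CH3 bonds (ester and ether) are cut. One alkylating reagent forms both, and the oxygen that becomes the ring B methyl ether is the one already present in the starting phenol. The forward step must alkylate a hindered, hydrogen-bonded phenol and a hindered carboxylate.

17 ⇒ 16. The ring C–CO2H bond ortho to the hydroxyl is cut. The phenol 16 already has the three methyls in the right places, and its para and one ortho position are blocked. The forward step must carboxylate the remaining ortho carbon, next to a methyl.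

## Other disconnections considered

Alternative 1: The cut removes the depside C–O bond and the ring A C1–C2 bond together, so ring A is not yet an arene when the rings are joined. In the forward direction the diketo-dioxinone A2 [2,2-dimethyl-6-(3-methyl-2,4-dioxopentyl)-4H-1,3-dioxin-4-one] would be heated with 21. Retro-(4+2) fragmentation of A2 would unmask the acylketene A3, whose ketene carbon the phenol oxygen of 21 would capture to give the aryl triketo ester A4. Cs2CO3 in the same flask should then bring about aldol closure of C1 onto the methyl ketone at C2 and dehydration, leading to the desformyl depside A1. Formylation of A1 at C5, the only free ring carbon of the whole molecule, would finish 22.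

In its favour: the hindered phenol attacks an unhindered ketene carbon, so the esterification, the weakest point of the chosen plan, is better solved here. The ring A phenols never need protection, and no diazo compound or photochemistry is involved.

Against it here: a phenol is a weaker ketene trap than an alcohol. The aryl β-keto ester in A4 is itself an acyl donor that Cs2CO3 can cleave. A4 has several enolisable positions, so O-cyclisation to a pyranone, retro-Claisen loss of acetyl from the methyl-branched diketone and aldol closure in the wrong sense all compete. A2 would itself need about three steps of strongly basic C-acylation chemistry.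

Comparison: on step economy this alternative is the better one (about five operations for ring A plus ester, against seven). On mechanism both are cascades, but the chosen one fixes the substituent order by connectivity alone, while this one depends on chemoselective enolate chemistry. On structure the chosen plan passes through stable, isolable benzoates, whereas A4 is a transient polycarbonyl compound.

Alternative 2: The cut goes through ring B at C1–C2 and C4–C5, taking the arene back to a cyclohexanedione. In the forward direction NaOMe would join the carbon between the two carbonyls of methyl 3-oxopentanoate A5 to the β-carbon of methyl tiglate A6 (Michael addition). The ethyl CH2 of the keto ester would then attack the tiglate ester carbonyl (Claisen closure), giving the dione A7 (methyl 3,5,6-trimethyl-2,4-dioxocyclohexane-1-carboxylate). Dehydrogenation would give the resorcylate A8 (methyl 2,4-dihydroxy-3,5,6-trimethylbenzoate), and O-methylation at the right oxygen would have to lead to 21.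

In its favour: two bulk esters and one pot place all six ring carbons, three methyls and both oxygens with no regiochemical ambiguity. No transition metal or pressure vessel is needed, and the stereocentres of A7 are irrelevant.

Against it here: A6 is an α,β-disubstituted and therefore slow, reversible Michael acceptor. Aromatisation must remove hydrogens from two adjacent methyl-bearing carbons. Most seriously, in A8 the hydroxyl that must become the methyl ether is the hydrogen-bonded, less reactive one, so a protect–methylate–deprotect sequence of three further steps would be needed.

Comparison: on cost and scalability this alternative is better. On step count the two are about equal (about five steps to 21 against four). On mechanism both are classical polar chemistry and equal. On structure the chosen sequence has the advantage that the two oxygens are differentiated from the start, one being present in 16 and the other introduced later. This alternative concerns ring B only, so ring A and the ester would still need steps 1–6 and 11.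

Alternative 3: The cut goes through ring B at C1–C6 and C2–C3. In the forward direction the ketene-acetal diene A9 [(3Z)-1,1-dimethoxy-2-methyl-3-(trimethylsilyloxy)penta-1,3-diene] and methyl but-2-ynoate A10 would undergo (4+2) cycloaddition. The nucleophilic CH(CH3) terminus of A9 bonds to the β-carbon of A10 (C3–C2) and the acetal carbon to the α-carbon (C6–C1). Loss of one acetal alkoxy group aromatises the adduct, and desilylation frees the C4 hydroxyl to give A11, which is identical with 21.

In its favour: it is the only plan that delivers ring B with all six substituents and with the two oxygens already differentiated in a single step. On this point it is better than the chosen ring B sequence. The regiochemistry is polarity-matched.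

Against it here: A9 is a fully substituted, hydrolytically fragile ketene acetal that would take two to three steps to make and must be used at once. Both diene termini and both alkyne carbons are substituted and A10 is a sluggish dienophile, so the heat required may divert A9 into silyl migration or Michael-type addition. A hexasubstituted benzene is formed in one event.

Comparison: step economy is equal or slightly better (three to four steps to 21 against four). On mechanism it is a pericyclic step comparable in spirit to the chosen key step. On structure it is less robust than substitution chemistry on the commercial arene 16. Like alternative 2, it concerns ring B only.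

Key step: step 4

Assumption on the chemistry: the two ring A hydroxyls of 15 are taken to be deactivated enough by hydrogen bonding (to CO2H and CHO) for 15 to be coupled without protection; the fallback for step 11 covers the opposite case.

Remark on locants: systematic names of ring A intermediates use benzoate locants, where benzoate C2, C3, C4, C5 and C6 correspond to ring A C6, C5, C4, C3 and C2.

## Route

Step 1
Reactants: 1 mesaconic acid [(2E)-2-methylbut-2-enedioic acid]; 2 benzyl alcohol
Product: 3 (2E)-4-(benzyloxy)-2-methyl-4-oxobut-2-enoic acid
Conditions: BnOH (1.0 equiv), TsOH·H2O (cat.), toluene, reflux, Dean–Stark; NaHCO3 partition, then acidify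
Reagents that add atoms: none
Why: Fischer esterification: the carboxyl on the CH carbon is less hindered than the one on the methyl-bearing carbon, whose tetrahedral intermediate is crowded, so one equivalent of alcohol should esterify it preferentially, and unreacted 1 and any diester are removed by bicarbonate partition. The E geometry is not touched.

Step 2
Reactants: 3 (2E)-4-(benzyloxy)-2-methyl-4-oxobut-2-enoic acid
Product: 5 benzyl (2E)-3-methyl-4-oxohex-2-enoate, via acid chloride 4 (not isolated)
Conditions: (COCl)2, DMF (cat.), CH2Cl2, 0 °C to rt, evaporate; Et2Zn (0.6 equiv), Pd(PPh3)4 (3 mol %), toluene, 0 °C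
Reagents that add atoms: diethylzinc, CC[Zn]CC
Why: Acid chloride formation through the chloroiminium species from oxalyl chloride and DMF, then Negishi acylation: the C–Cl bond adds oxidatively to zerovalent palladium, ethyl is transferred from zinc and the ketone is released by reductive elimination. Diethylzinc alone does not add to enoates, ketones or benzyl esters at 0 °C, and the E geometry keeps 4 from closing to a cyclic anhydride.

Step 3
Reactants: 5 benzyl (2E)-3-methyl-4-oxohex-2-enoate
Product: 7 benzyl (2E)-5-diazo-3-methyl-4-oxohex-2-enoate, via trifluoroacetyl diketone 6 (not isolated)
Conditions: LiN(SiMe3)2, THF, −78 °C; CF3CO2CH2CF3, −78 °C; aq. HCl; then 4-AcNHC6H4SO2N3, Et3N, H2O (1 equiv), MeCN, rt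
Reagents that add atoms: 4-acetamidobenzenesulfonyl azide, CC(=O)Nc1ccc(cc1)S(=O)(=O)N=[N+]=[N-]
Why: Detrifluoroacetylative diazo transfer (a deacylative Regitz-type transfer): the ethyl CH2 is the only enolisable position next to the ketone, its lithium enolate is C-acylated within minutes at −78 °C, and the 1,3-diketone 6 is acidic enough for Et3N to promote diazo transfer with the trifluoroacetyl group leaving on the sulfonamide nitrogen. This reaches 7 without a diazoalkane and so without dipolar cycloaddition to the electron-poor alkene, and the sulfonyl azide chosen is among the least shock-sensitive.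

Step 4
Reactants: 7 benzyl (2E)-5-diazo-3-methyl-4-oxohex-2-enoate; 8 ethoxyacetylene
Product: 13 benzyl 4-ethoxy-2-hydroxy-5,6-dimethylbenzoate, via vinylketene 9 (not isolated), via vinylcyclobutenone 10 (not isolated), via dienylketene 11 (not isolated), via cyclohexadienone 12 (not isolated)
Conditions: hν (300 nm), 8 (2–3 equiv, commercial hexane solution), ClCH2CH2Cl, rt; then 80 °C
Reagents that add atoms: none
Why: Direct irradiation expels N2 from 7 and the alkenyl group migrates to the diazo carbon (photochemical Wolff rearrangement), giving the methyl(vinyl)ketene 9. The nucleophilic CH carbon of the ynol ether 8 attacks the ketene carbonyl carbon and the (2+2) cycloaddition closes to the 4-vinylcyclobutenone 10, which forms C6–C5 and C4–C3 and sets OEt meta to the future phenol oxygen with C5–H between them. Four-electron electrocyclic opening of 10, under the lamp or on warming to 80 °C, breaks the bond between the carbonyl carbon and the quaternary carbon and gives the dienylketene 11, whose thermal disrotatory six-electron electrocyclisation joins the ketene carbon to the ester-bearing alkene carbon (C6–C1) and gives the dienone 12, which enolises to the phenol 13. The closest known reaction type is the Danheiser benzannulation in its photochemical Wolff variant, in which α-diazo enones and alkoxy- or siloxyalkynes give resorcinol monoethers. Ring A is the only ring that remains and it is closed by the six-electron electrocyclisation, the four-membered ring of 10 being only a relay. No lasting stereocentre is created, because the quaternary carbon of 10 and the sp3 carbon of 12 are erased by ring opening and enolisation, and the alkene geometry of 7 has no bearing on the closure. The step needs regioselectivity in the (2+2) event, which the polarisation of the ynol ether secures, and chemoselectivity for Wolff migration over a 1,2-hydrogen shift from the methyl group, which singlet-state photolysis at room temperature with 8 in excess should favour, while the hydrogen-bonded salicylate hydroxyl of 13 is a poor trap for the ketene.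

Step 5
Reactants: 13 benzyl 4-ethoxy-2-hydroxy-5,6-dimethylbenzoate
Product: 14 benzyl 4-ethoxy-3-formyl-2-hydroxy-5,6-dimethylbenzoate
Conditions: Cl2CHOMe, TiCl4, CH2Cl2, −10 to 0 °C; aq. HCl
Reagents that add atoms: dichloromethyl methyl ether, COC(Cl)Cl; water, O
Why: Rieche formylation: TiCl4 binds the phenoxide and delivers the electrophile derived from the dichloromethyl ether to the ortho carbon, which is also the only unsubstituted position of the ring (C5 of ring A) and is activated by both oxygens; hydrolysis of the chloro ether gives the aldehyde. The phenyl ring of the benzyl ester is not activated and should not react.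

Step 6
Reactants: 14 benzyl 4-ethoxy-3-formyl-2-hydroxy-5,6-dimethylbenzoate
Product: 15 3-formyl-2,4-dihydroxy-5,6-dimethylbenzoic acid
Conditions: BCl3 (4 equiv), CH2Cl2, −78 °C to rt; ice-water
Reagents that add atoms: none
Why: Lewis acid dealkylation: boron held between the formyl oxygen and the ether oxygen activates the O–ethyl bond for chloride attack, and the benzyl ester is cleaved by boron-assisted ionisation to benzyl chloride; the methyl ether that would be at risk is not yet in the molecule. The ring has no free position for Friedel–Crafts benzylation, and the cold aqueous quench avoids decarboxylation of the hydroxy acid.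

Step 7
Reactants: 16 2,4,5-trimethylphenol
Product: 17 2-hydroxy-3,5,6-trimethylbenzoic acid
Conditions: NaH, THF, evaporate; CO2 (20 bar), 160 °C; aq. HCl
Reagents that add atoms: carbon dioxide, O=C=O
Why: Kolbe–Schmitt carboxylation: the sodium phenoxide–CO2 complex delivers CO2 to an ortho carbon, and since the para and one ortho position carry methyls, only the carbon between the hydroxyl and a methyl can react.

Step 8
Reactants: 17 2-hydroxy-3,5,6-trimethylbenzoic acid
Product: 18 methyl 2-methoxy-3,5,6-trimethylbenzoate
Conditions: MeI (3 equiv), K2CO3, DMF, 50 °C
Reagents that add atoms: iodomethane, CI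
Why: Double SN2 O-methylation of carboxylate and phenoxide (Williamson type); alkylation at oxygen sidesteps the crowded tetrahedral intermediate that acid-catalysed esterification of this 2,6-disubstituted acid would need. Warming in DMF is needed for the hydrogen-bonded, flanked phenol.

Step 9
Reactants: 18 methyl 2-methoxy-3,5,6-trimethylbenzoate
Product: 19 methyl 4-bromo-2-methoxy-3,5,6-trimethylbenzoate
Conditions: NBS, CF3CO2H, H2SO4 (cat.), rt, dark
Reagents that add atoms: N-bromosuccinimide, O=C1CCC(=O)N1Br
Why: Electrophilic aromatic bromination at the single unsubstituted ring carbon, which is ortho to two methyls; ionic conditions in the dark suppress benzylic bromination. Methylating first (step 8) removes the ipso-bromodecarboxylation pathway that is open to the salicylic acid 17.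

Step 10
Reactants: 19 methyl 4-bromo-2-methoxy-3,5,6-trimethylbenzoate
Product: 21 methyl 4-hydroxy-2-methoxy-3,5,6-trimethylbenzoate, via pinacol boronate 20 (not isolated)
Conditions: B2pin2, Pd(OAc)2 (cat.), SPhos, KOAc, dioxane, 90 °C; then 30% H2O2, aq. NaOH, THF, 0 °C; aq. HCl
Reagents that add atoms: hydrogen peroxide, OO
Why: Miyaura borylation followed by oxidation of the C–B bond: the bulky, electron-rich biaryl phosphine lets zerovalent palladium insert into the doubly ortho-methylated C–Br bond, and hydroperoxide then triggers aryl migration from boron to oxygen at the same carbon. The methyl ester, flanked by OMe and methyl, is too hindered to be saponified during the short, cold basic oxidation.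

Step 11
Reactants: 15 3-formyl-2,4-dihydroxy-5,6-dimethylbenzoic acid; 21 methyl 4-hydroxy-2-methoxy-3,5,6-trimethylbenzoate
Product: 22 3-methoxy-4-(methoxycarbonyl)-2,5,6-trimethylphenyl 3-formyl-2,4-dihydroxy-5,6-dimethylbenzoate (CNP0206150.0)
Conditions: 15 (1 equiv), 21 (1.2 equiv), (CF3CO)2O, toluene, 0 °C to rt; aq. NaHCO3
Reagents that add atoms: none
Why: Mixed-anhydride esterification with trifluoroacetic anhydride, the classical depside coupling: the di-ortho-substituted acid forms an acyl trifluoroacetate that ionises towards an acylium ion, which the phenol oxygen of 21 captures. Both ring A hydroxyls are hydrogen-bonded and electron-poor and should compete poorly, and any aryl trifluoroacetates are hydrolysed in the bicarbonate work-up.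

## Compound list

1 | mesaconic acid, (2E)-2-methylbut-2-enedioic acid | OC(=O)/C=C(\C)C(=O)O | starting material
2 | benzyl alcohol | OCc1ccccc1 | starting material
3 | (2E)-4-(benzyloxy)-2-methyl-4-oxobut-2-enoic acid | OC(=O)/C(C)=C/C(=O)OCc1ccccc1 | intermediate
4 | benzyl (2E)-4-chloro-3-methyl-4-oxobut-2-enoate (acid chloride, not isolated) | ClC(=O)/C(C)=C/C(=O)OCc1ccccc1 | intermediate
5 | benzyl (2E)-3-methyl-4-oxohex-2-enoate | CCC(=O)/C(C)=C/C(=O)OCc1ccccc1 | intermediate
6 | benzyl (2E)-7,7,7-trifluoro-3,5-dimethyl-4,6-dioxohept-2-enoate (racemic at C5, largely enolised, not isolated) | CC(C(=O)C(F)(F)F)C(=O)/C(C)=C/C(=O)OCc1ccccc1 | intermediate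
7 | benzyl (2E)-5-diazo-3-methyl-4-oxohex-2-enoate | CC(=[N+]=[N-])C(=O)/C(C)=C/C(=O)OCc1ccccc1 | intermediate
8 | ethoxyacetylene (ethoxyethyne) | C#COCC | starting material
9 | benzyl (2E)-3,4-dimethyl-5-oxopenta-2,4-dienoate (vinylketene, not isolated) | O=C=C(C)/C(C)=C/C(=O)OCc1ccccc1 | intermediate
10 | benzyl (2E)-3-(2-ethoxy-1-methyl-4-oxocyclobut-2-en-1-yl)but-2-enoate (racemic, not isolated) | CCOC1=CC(=O)C1(C)/C(C)=C/C(=O)OCc1ccccc1 | intermediate
11 | benzyl (2E,4E)-5-ethoxy-3,4-dimethyl-7-oxohepta-2,4,6-trienoate (dienylketene, not isolated) | O=C=C\C(OCC)=C(C)/C(C)=C/C(=O)OCc1ccccc1 | intermediate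
12 | benzyl 4-ethoxy-5,6-dimethyl-2-oxocyclohexa-3,5-diene-1-carboxylate (racemic, not isolated) | CCOC1=CC(=O)C(C(=O)OCc2ccccc2)C(C)=C1C | intermediate
13 | benzyl 4-ethoxy-2-hydroxy-5,6-dimethylbenzoate | CCOc1cc(O)c(C(=O)OCc2ccccc2)c(C)c1C | intermediate
14 | benzyl 4-ethoxy-3-formyl-2-hydroxy-5,6-dimethylbenzoate | CCOc1c(C)c(C)c(C(=O)OCc2ccccc2)c(O)c1C=O | intermediate
15 | 3-formyl-2,4-dihydroxy-5,6-dimethylbenzoic acid | Cc1c(C)c(C(=O)O)c(O)c(C=O)c1O | intermediate
16 | 2,4,5-trimethylphenol | Cc1cc(C)c(C)cc1O | starting material
17 | 2-hydroxy-3,5,6-trimethylbenzoic acid | Cc1cc(C)c(O)c(C(=O)O)c1C | intermediate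
18 | methyl 2-methoxy-3,5,6-trimethylbenzoate | COC(=O)c1c(C)c(C)cc(C)c1OC | intermediate
19 | methyl 4-bromo-2-methoxy-3,5,6-trimethylbenzoate | COC(=O)c1c(C)c(C)c(Br)c(C)c1OC | intermediate
20 | methyl 2-methoxy-3,5,6-trimethyl-4-(4,4,5,5-tetramethyl-1,3,2-dioxaborolan-2-yl)benzoate (pinacol boronate, not isolated) | COC(=O)c1c(C)c(C)c(B2OC(C)(C)C(C)(C)O2)c(C)c1OC | intermediate
21 | methyl 4-hydroxy-2-methoxy-3,5,6-trimethylbenzoate | COC(=O)c1c(C)c(C)c(O)c(C)c1OC | intermediate
22 | 3-methoxy-4-(methoxycarbonyl)-2,5,6-trimethylphenyl 3-formyl-2,4-dihydroxy-5,6-dimethylbenzoate (CNP0206150.0) | COC(=O)c1c(C)c(C)c(OC(=O)c2c(C)c(C)c(O)c(C=O)c2O)c(C)c1OC | target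

## Step count and least certain steps

Total step count: 11. Longest linear sequence: 7 steps (steps 1–6 and 11). The ring B branch (steps 7–10) joins at step 11.

**Step 4 (key step).** After loss of N2, a 1,2-hydrogen shift from the methyl on the carbene carbon may compete with alkenyl migration, since disubstituted diazo ketones populate conformers that favour free-carbene chemistry. Photoisomerisation of the enoate to the Z isomer may also let the ketene be captured by the now cis ester carbonyl before 8 can add. The fallback replaces the pericyclic cascade by a polar Michael–Claisen annulation followed by aromatisation; it sets out from 2 and returns at 15. Esterification of malonic acid with 2 (TsOH, toluene, Dean–Stark) would give dibenzyl malonate F1. With NaH in THF, F1 and (E)-3-methylpent-3-en-2-one should undergo Michael addition and then Claisen closure of the methyl ketone carbon onto one ester, so that benzyl 5,6-dimethyl-2,4-dioxocyclohexane-1-carboxylate F2 results. Bromination–dehydrobromination of F2 (Br2, DMF, 0 then 80 °C) would aromatise it to benzyl 2,4-dihydroxy-5,6-dimethylbenzoate F3, and Rieche formylation of F3 (TiCl4, Cl2CHOMe) at its only free ring carbon would furnish benzyl 3-formyl-2,4-dihydroxy-5,6-dimethylbenzoate F4. BCl3 in CH2Cl2 would finally cleave the benzyl ester of F4 to 15.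

**Step 3.** The amide base or the newly formed enolate may add in conjugate fashion to the doubly activated alkene of 5 (oligomerisation), or deprotonation may occur at the C3 methyl, before trifluoroacetylation takes place. The fallback avoids strong base altogether; it sets out from 5 and returns at 7. Riley oxidation of the ketone methylene of 5 (SeO2, dioxane, 80 °C) would give benzyl (2E)-3-methyl-4,5-dioxohex-2-enoate F5. One equivalent of TsNHNH2 in MeOH at 0 °C should condense with F5 at the less hindered acetyl carbonyl and give benzyl (2E)-3-methyl-5-[2-(4-methylbenzenesulfonyl)hydrazinylidene]-4-oxohex-2-enoate F6. Et3N in CH2Cl2 would then eliminate sulfinate from F6 (Bamford–Stevens-type diazo formation) and give 7.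

**Step 11.** The activated carboxyl of one molecule of 15 may be captured by the C4 hydroxyl of another (self-acylation to oligomeric esters), or attack by the hindered, electron-poor phenol 21 may be too slow. The fallback protects the C4 oxygen before coupling and formylates afterwards; it sets out from 13 and returns at 22. BBr3 (CH2Cl2, −78 to 0 °C) would convert 13 into 2,4-dihydroxy-5,6-dimethylbenzoic acid F7. Treating F7 with BnBr (2.2 equiv) and K2CO3 in acetone would give benzyl 4-(benzyloxy)-2-hydroxy-5,6-dimethylbenzoate F8, the hydrogen-bonded hydroxyl staying free, and KOH in DMSO/H2O at 80 °C would saponify F8 to 4-(benzyloxy)-2-hydroxy-5,6-dimethylbenzoic acid F9. Coupling of F9 with 21 by (CF3CO)2O in toluene would give 3-methoxy-4-(methoxycarbonyl)-2,5,6-trimethylphenyl 4-(benzyloxy)-2-hydroxy-5,6-dimethylbenzoate F10. Rieche formylation of F10 (TiCl4, Cl2CHOMe) ortho to the free hydroxyl would give 3-methoxy-4-(methoxycarbonyl)-2,5,6-trimethylphenyl 4-(benzyloxy)-3-formyl-2-hydroxy-5,6-dimethylbenzoate F11. BCl3 with pentamethylbenzene in CH2Cl2 at −78 °C would remove the benzyl ether of F11 without touching the ring B methyl ether and give 22.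

**Step 10.** Oxidative addition and transmetalation at the doubly ortho-methylated C–Br bond may be slow, so that protodebromination back to 18 outruns borylation. The fallback installs the oxygen by formylation and oxidative aryl migration; it sets out from 18 and returns at 21. Rieche formylation of 18 (TiCl4, Cl2CHOMe) at its only free ring carbon would give methyl 4-formyl-2-methoxy-3,5,6-trimethylbenzoate F12. Oxidation of F12 with mCPBA in CH2Cl2 (Baeyer–Villiger oxidation with aryl migration, favoured because the flanked formyl group is twisted out of conjugation) would give methyl 4-(formyloxy)-2-methoxy-3,5,6-trimethylbenzoate F13. K2CO3 in MeOH at 0 °C would cleave the formate of F13 much faster than the hindered benzoate and give 21.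

**Step 1.** Site discrimination between the two carboxyls may be incomplete, and esterification at the hindered carboxyl would give a regioisomeric monoester that is hard to separate from 3. The fallback builds the alkene with the two carboxyls already differentiated; it sets out from 2 and returns at 3. Esterification of L-tartaric acid with 2 (TsOH, toluene, Dean–Stark) would give dibenzyl (2R,3R)-2,3-dihydroxybutanedioate F14. HIO4 in Et2O would cleave the diol of F14 to benzyl 2-oxoacetate F15. Wittig olefination of F15 with tert-butyl 2-(triphenylphosphoranylidene)propanoate (CH2Cl2, rt; stabilised ylide, E-selective) would give 4-benzyl 1-tert-butyl (2E)-2-methylbut-2-enedioate F16. CF3CO2H in CH2Cl2 would remove the tert-butyl group of F16 and give 3.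

## Further compounds

F1 | step 4 | dibenzyl malonate | O=C(CC(=O)OCc1ccccc1)OCc1ccccc1
F2 | step 4 | benzyl 5,6-dimethyl-2,4-dioxocyclohexane-1-carboxylate (mixture of diastereomers and enol forms) | CC1C(C)C(C(=O)OCc2ccccc2)C(=O)CC1=O
F3 | step 4 | benzyl 2,4-dihydroxy-5,6-dimethylbenzoate | Cc1c(C)c(C(=O)OCc2ccccc2)c(O)cc1O
F4 | step 4 | benzyl 3-formyl-2,4-dihydroxy-5,6-dimethylbenzoate | Cc1c(C)c(C(=O)OCc2ccccc2)c(O)c(C=O)c1O
F5 | step 3 | benzyl (2E)-3-methyl-4,5-dioxohex-2-enoate | CC(=O)C(=O)/C(C)=C/C(=O)OCc1ccccc1
F6 | step 3 | benzyl (2E)-3-methyl-5-[2-(4-methylbenzenesulfonyl)hydrazinylidene]-4-oxohex-2-enoate (C=N geometry not defined) | CC(=NNS(=O)(=O)c1ccc(C)cc1)C(=O)/C(C)=C/C(=O)OCc1ccccc1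
F7 | step 11 | 2,4-dihydroxy-5,6-dimethylbenzoic acid | Cc1c(C)c(C(=O)O)c(O)cc1O
F8 | step 11 | benzyl 4-(benzyloxy)-2-hydroxy-5,6-dimethylbenzoate | Cc1c(C)c(C(=O)OCc2ccccc2)c(O)cc1OCc1ccccc1
F9 | step 11 | 4-(benzyloxy)-2-hydroxy-5,6-dimethylbenzoic acid | Cc1c(C)c(C(=O)O)c(O)cc1OCc1ccccc1
F10 | step 11 | 3-methoxy-4-(methoxycarbonyl)-2,5,6-trimethylphenyl 4-(benzyloxy)-2-hydroxy-5,6-dimethylbenzoate | COC(=O)c1c(C)c(C)c(OC(=O)c2c(C)c(C)c(OCc3ccccc3)cc2O)c(C)c1OC
F11 | step 11 | 3-methoxy-4-(methoxycarbonyl)-2,5,6-trimethylphenyl 4-(benzyloxy)-3-formyl-2-hydroxy-5,6-dimethylbenzoate | COC(=O)c1c(C)c(C)c(OC(=O)c2c(C)c(C)c(OCc3ccccc3)c(C=O)c2O)c(C)c1OC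
F12 | step 10 | methyl 4-formyl-2-methoxy-3,5,6-trimethylbenzoate | COC(=O)c1c(C)c(C)c(C=O)c(C)c1OC
F13 | step 10 | methyl 4-(formyloxy)-2-methoxy-3,5,6-trimethylbenzoate | COC(=O)c1c(C)c(C)c(OC=O)c(C)c1OC
F14 | step 1 | dibenzyl (2R,3R)-2,3-dihydroxybutanedioate | O=C(OCc1ccccc1)[C@H](O)[C@@H](O)C(=O)OCc1ccccc1
F15 | step 1 | benzyl 2-oxoacetate | O=CC(=O)OCc1ccccc1
F16 | step 1 | 4-benzyl 1-tert-butyl (2E)-2-methylbut-2-enedioate | CC(C)(C)OC(=O)/C(C)=C/C(=O)OCc1ccccc1
A1 | alternative 1 | 3-methoxy-4-(methoxycarbonyl)-2,5,6-trimethylphenyl 2,4-dihydroxy-5,6-dimethylbenzoate (desformyl depside) | COC(=O)c1c(C)c(C)c(OC(=O)c2c(C)c(C)c(O)cc2O)c(C)c1OC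
A2 | alternative 1 | 2,2-dimethyl-6-(3-methyl-2,4-dioxopentyl)-4H-1,3-dioxin-4-one | CC(=O)C(C)C(=O)CC1=CC(=O)OC(C)(C)O1
A3 | alternative 1 | 6-methyl-3,5,7-trioxooct-1-en-1-one (acylketene) | CC(=O)C(C)C(=O)CC(=O)C=C=O
A4 | alternative 1 | 3-methoxy-4-(methoxycarbonyl)-2,5,6-trimethylphenyl 6-methyl-3,5,7-trioxooctanoate | COC(=O)c1c(C)c(C)c(OC(=O)CC(=O)CC(=O)C(C)C(C)=O)c(C)c1OC
A5 | alternative 2 | methyl 3-oxopentanoate | CCC(=O)CC(=O)OC
A6 | alternative 2 | methyl tiglate, methyl (2E)-2-methylbut-2-enoate | C/C=C(\C)C(=O)OC
A7 | alternative 2 | methyl 3,5,6-trimethyl-2,4-dioxocyclohexane-1-carboxylate (mixture of diastereomers and enol forms) | COC(=O)C1C(C)C(C)C(=O)C(C)C1=O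
A8 | alternative 2 | methyl 2,4-dihydroxy-3,5,6-trimethylbenzoate | COC(=O)c1c(C)c(C)c(O)c(C)c1O
A9 | alternative 3 | (3Z)-1,1-dimethoxy-2-methyl-3-(trimethylsilyloxy)penta-1,3-diene | COC(OC)=C(C)/C(O[Si](C)(C)C)=C/C
A10 | alternative 3 | methyl but-2-ynoate | CC#CC(=O)OC
A11 | alternative 3 | methyl 4-hydroxy-2-methoxy-3,5,6-trimethylbenzoate (identical with 21) | COC(=O)c1c(C)c(C)c(O)c(C)c1OC
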